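Numbering (daucane): the cyclopentane is C1 (quaternary, CH3), C2, C3, C4 (C(OH)iPr) and C5 (ring-fusion CH); the cycloheptene is C1, C5, C6 (OAr), C7, C8 (=C–CH3), C9 and C10 (OAng).
Endgame: the two esters go on last (O6, then O10). The isopropyl group adds to a C4 ketone opposite the C1 methyl, and the cycloheptene is closed at C8=C9 by ring-closing metathesis.
Key disconnection and enabling feature: C4(O)–C5–C6(O) is an aldol triad whose α-carbon C5 is also bonded to the quaternary C1. C5 is therefore removed as a one-carbon carbenoid: a 1-(dibromomethyl)cyclobutanol (ring C1–C2–C3–C4) enlarges by shift of C1 from C4 to C5, and the resulting enolate is trapped by 3-methylbut-3-enal (C6–C8).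
The cyclobutanone carrying C1 and C10 comes from an (E)-dienylcyclopropanol by asymmetric epoxidation of C1=C10 followed by a cyclopropanol-to-cyclobutanone shift.
Ring order: cyclopropane, cyclobutane, cyclopentane, then cycloheptene.

Key step: step 8

Remark: β is the face of the bicycle that carries the C1 methyl group, and α is the opposite face.
Remark: the C4 center of 10 is destroyed again in step 8, so the drawn epimer (attack anti to the C10 arm) is only the expected major one.

Step 1
Reactants: 1 [(1-ethoxycyclopropyl)oxy]trimethylsilane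
Product: 3 1-ethynylcyclopropan-1-ol, via 1-ethoxycyclopropan-1-ol 2 (not isolated)
Conditions: MeOH, rt, evaporate; HC≡CMgBr (2.5 equiv), THF, 0 °C to reflux; then H2O
Reagents that add atoms: ethynylmagnesium bromide, C#C[Mg]Br
Why: Methanolysis frees hemiacetal 2, whose magnesium salt releases cyclopropanone in the flask, and the alkynyl Grignard reagent adds to it (1,2-addition to a cyclopropanone equivalent) without forming a stereocenter.

Step 2
Reactants: 3 1-ethynylcyclopropan-1-ol
Product: 4 1-(but-3-en-1-yn-1-yl)cyclopropan-1-ol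
Conditions: vinyl bromide, PdCl2(PPh3)2 (2 mol %), CuI (4 mol %), iPr2NH, THF, rt
Reagents that add atoms: vinyl bromide, C=CBr
Why: Sonogashira coupling of the terminal alkyne with vinyl bromide runs at room temperature under amine conditions, where the tertiary cyclopropanol ring should stay closed.

Step 3
Reactants: 4 1-(but-3-en-1-yn-1-yl)cyclopropan-1-ol
Product: 6 1-[(2E)-penta-2,4-dien-2-yl]cyclopropan-1-ol, via chelated dienylmagnesium alkoxide 5 (not isolated)
Conditions: MeMgBr (3 equiv), CuI (15 mol %), THF, 0 °C to rt; then H2O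
Reagents that add atoms: methylmagnesium bromide, C[Mg]Br
Why: In this copper-catalysed, alkoxide-directed anti-carbomagnesiation of a propargylic alcohol, methyl adds to the proximal alkyne carbon C1 and magnesium ends on C10 cis to the carbinol in chelate 5, so protonolysis should give only the (E)-alkene with the vinyl group trans to the cyclopropanol.

Step 4
Reactants: 6 1-[(2E)-penta-2,4-dien-2-yl]cyclopropan-1-ol
Product: 8 (2R)-2-[(1R)-1-hydroxyprop-2-en-1-yl]-2-methylcyclobutan-1-one, via epoxy cyclopropanol 7 (not isolated)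
Conditions: D-fructose-derived Shi ketone (30 mol %), KHSO5 (as 2KHSO5·KHSO4·K2SO4), K2CO3, Bu4NHSO4, MeCN/CH2(OMe)2, aq Na2B4O7 buffer, 0 °C; crude 7, BF3·OEt2 (10 mol %), CH2Cl2, −78 °C
Reagents that add atoms: potassium peroxymonosulfate, [K+].[O-]S(=O)(=O)OO
Why: Shi asymmetric epoxidation should take the trisubstituted, more electron-rich C1=C10 bond of the diene on the face set by the ketone (C10 becomes R), and the α-hydroxy epoxide then undergoes a semipinacol shift in which a cyclopropane CH2 moves to C1 anti to the breaking C1–O bond, so the (E)-geometry becomes the C1/C10 pair with O10 trans to the C1 methyl.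

Step 5
Reactants: 8 (2R)-2-[(1R)-1-hydroxyprop-2-en-1-yl]-2-methylcyclobutan-1-one
Product: 9 (2R)-2-{(1R)-1-[(tert-butyldimethylsilyl)oxy]prop-2-en-1-yl}-2-methylcyclobutan-1-one
Conditions: TBSOTf, 2,6-lutidine, CH2Cl2, −78 to 0 °C
Reagents that add atoms: tert-butyldimethylsilyl triflate, CC(C)(C)[Si](C)(C)OS(=O)(=O)C(F)(F)F
Why: Silylation with a silyl triflate and a hindered pyridine is non-basic enough to avoid retro-aldol cleavage of the β-hydroxy cyclobutanone.

Step 6
Reactants: 9 (2R)-2-{(1R)-1-[(tert-butyldimethylsilyl)oxy]prop-2-en-1-yl}-2-methylcyclobutan-1-one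
Product: 10 (1R,2R)-1-(dibromomethyl)-2-methyl-2-{(1R)-1-[(tert-butyldimethylsilyl)oxy]prop-2-en-1-yl}cyclobutan-1-ol (CHBr2 cis to the methyl group)
Conditions: CH2Br2, LiN(iPr)2, THF, −90 °C; then 9, −90 to −78 °C; then H2O
Reagents that add atoms: dibromomethane, BrCBr
Why: Preformed dibromomethyllithium undergoes 1,2-addition to the strained and very electrophilic cyclobutanone, expected anti to the bulky C10 arm, and the new C4 center is lost again in step 8.

Step 7
Reactants: 11 3-methylbut-3-en-1-ol
Product: 12 3-methylbut-3-enal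
Conditions: Dess–Martin periodinane, NaHCO3, CH2Cl2, 0 °C; used at once as a solution
Reagents that add atoms: none
Why: Buffered Dess–Martin oxidation should give the β,γ-unsaturated aldehyde without migration of the double bond into conjugation.

Step 8
Reactants: 10 (1R,2R)-1-(dibromomethyl)-2-methyl-2-{(1R)-1-[(tert-butyldimethylsilyl)oxy]prop-2-en-1-yl}cyclobutan-1-ol; 12 3-methylbut-3-enal
Product: 16 (2S,3S)-2-[(1S)-1-hydroxy-3-methylbut-3-en-1-yl]-3-methyl-3-{(1R)-1-[(tert-butyldimethylsilyl)oxy]prop-2-en-1-yl}cyclopentan-1-one, via lithium β-oxido carbenoid 13 (not isolated), via lithium enolate 14 (not isolated), via chlorozinc enolate 15 (not isolated)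
Conditions: n-BuLi (2.05 equiv), THF, −78 °C, then to −20 °C; ZnCl2 (1.1 equiv), −78 °C; 12 (1.5 equiv), −78 to −40 °C; then H2O
Reagents that add atoms: none
Why: Proposed new method: the first equivalent of n-BuLi deprotonates the carbinol and the second exchanges one bromine, and in the resulting β-oxido carbenoid 13 the C4–C1 bond lying anti to C5–Br shifts from C4 to C5 with loss of LiBr, so that the cyclobutane C1–C2–C3–C4 takes C5 into the ring and leaves as the amine-free cyclopentanone enolate 14 (C4(OLi)=C5H beside the quaternary C1), which after exchange to the less basic zinc enolate 15 adds to aldehyde 12 to form C5–C6. The closest known reaction types are the β-oxido carbenoid ring enlargement of dihalomethyllithium adducts of cycloalkanones and the trapping by electrophiles of the enolates set free from magnesium β-oxido carbenoids; new are the α-quaternary cyclobutanol as substrate and the coupling of the enlargement to a diastereoselective aldol addition. No ring is closed by cyclisation: the five-membered ring arises by one-carbon enlargement of the four-membered ring through a 1,2-shift with retention at the migrating C1, driven by loss of cyclobutane strain and formation of the enolate. C5 is controlled by the quaternary C1, since the aldehyde should reach the enolate on the face of the small methyl group and away from the C10H(OTBS)vinyl arm, which places H5 trans to the methyl group. C6 is controlled by the closed chair (Zimmerman–Traxler) transition state of the ring-locked E(O)-enolate, which leads to the anti aldol that is also the more stable zinc chelate. The step needs migration of C1 and not of C3, secured by the higher migratory aptitude of the fully substituted carbon and by the conformer with bromide anti to the bulky C1 being the least crowded, and it needs the enolate on the hindered C5 side, which follows from the mechanism and is kept by the absence of any proton source.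

Step 9
Reactants: 16 (2S,3S)-2-[(1S)-1-hydroxy-3-methylbut-3-en-1-yl]-3-methyl-3-{(1R)-1-[(tert-butyldimethylsilyl)oxy]prop-2-en-1-yl}cyclopentan-1-one
Product: 17 (1S,5S,6S,10R)-10-[(tert-butyldimethylsilyl)oxy]-6-hydroxy-1,8-dimethylbicyclo[5.3.0]dec-8-en-4-one (daucane numbering; trans ring fusion, H5 α, O6 α, O10 α)
Conditions: second-generation Grubbs catalyst (5 mol %), toluene (2 mM), 80 °C, Ar sparge
Reagents that add atoms: none
Why: Ring-closing metathesis between the vinyl group and the 1,1-disubstituted alkene closes the seven-membered ring as its trisubstituted C8=C9 alkene with loss of ethene, and the trans relation of the two arms on C1 and C5 is kept.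

Step 10
Reactants: 17 (1S,5S,6S,10R)-10-[(tert-butyldimethylsilyl)oxy]-6-hydroxy-1,8-dimethylbicyclo[5.3.0]dec-8-en-4-one
Product: 18 (1S,4R,5S,6S,10R)-10-[(tert-butyldimethylsilyl)oxy]dauc-8-ene-4,6-diol (4β-OH, 4α-isopropyl)
Conditions: iPrMgCl (3 equiv), LaCl3·2LiCl (1 equiv), THF, −40 to 0 °C; then H2O
Reagents that add atoms: isopropylmagnesium chloride, CC(C)[Mg]Cl
Why: Lanthanum-promoted Grignard 1,2-addition suppresses enolisation and reduction, and the reagent should attack C4 from the α face, opposite the axial C1 methyl and on the side of the C6 alkoxide, which gives the β tertiary alcohol.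

Step 11
Reactants: 18 (1S,4R,5S,6S,10R)-10-[(tert-butyldimethylsilyl)oxy]dauc-8-ene-4,6-diol; 19 4-acetoxybenzoyl chloride
Product: 20 6-O-(4-acetoxybenzoyl) derivative of 18
Conditions: pyridine, DMAP (cat.), CH2Cl2, 0 °C to rt
Reagents that add atoms: none
Why: DMAP-catalysed acylation takes the only secondary alcohol, because the tertiary C4 hydroxyl is too hindered to react.

Step 12
Reactants: 20 6-O-(4-acetoxybenzoyl) derivative of 18
Product: 21 (1S,4R,5S,6S,10R)-6-(4-acetoxybenzoyloxy)dauc-8-ene-4,10-diol
Conditions: HF·pyridine, pyridine, THF, 0 °C to rt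
Reagents that add atoms: none
Why: Fluoride-mediated desilylation under weakly acidic conditions should leave the aryl acetate, the benzoate and the tertiary alcohol untouched.

Step 13
Reactants: 21 (1S,4R,5S,6S,10R)-6-(4-acetoxybenzoyloxy)dauc-8-ene-4,10-diol; 22 angelic acid ((2Z)-2-methylbut-2-enoic acid)
Product: 24 10-O-angeloyl derivative of 21, via angelic 2,4,6-trichlorobenzoic anhydride 23 (not isolated)
Conditions: 2,4,6-trichlorobenzoyl chloride, Et3N, toluene, rt; then 21, 80 °C
Reagents that add atoms: none
Why: Yamaguchi esterification through mixed anhydride 23 without a nucleophilic catalyst is the variant that keeps the (Z)-geometry of angelates, and it acylates O10 with retention at C10.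

Step 14
Reactants: 24 10-O-angeloyl derivative of 21
Product: 25 target, (1S,4R,5S,6S,10R)-10-angeloyloxy-6-(4-hydroxybenzoyloxy)dauc-8-en-4-ol
Conditions: pyrrolidine (3 equiv), CH2Cl2, 0 °C
Reagents that add atoms: none
Why: Chemoselective aminolysis removes the activated phenyl acetate, while the alkyl benzoate and the hindered α,β-disubstituted angelate should react far more slowly.

Compound list
1 | [(1-ethoxycyclopropyl)oxy]trimethylsilane | CCOC1(CC1)O[Si](C)(C)C | starting material
2 | 1-ethoxycyclopropan-1-ol | CCOC1(O)CC1 | intermediate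
3 | 1-ethynylcyclopropan-1-ol | C#CC1(O)CC1 | intermediate
4 | 1-(but-3-en-1-yn-1-yl)cyclopropan-1-ol | C=CC#CC1(O)CC1 | intermediate
5 | chelated dienylmagnesium alkoxide (spiro oxamagnesacyclopentene) | C=CC1=C(C)C2(CC2)O[Mg]1 | intermediate
6 | 1-[(2E)-penta-2,4-dien-2-yl]cyclopropan-1-ol | C=C/C=C(\C)C1(O)CC1 | intermediate
7 | 1-[(2S,3R)-3-ethenyl-2-methyloxiran-2-yl]cyclopropan-1-ol | C=C[C@H]1O[C@]1(C)C2(O)CC2 | intermediate
8 | (2R)-2-[(1R)-1-hydroxyprop-2-en-1-yl]-2-methylcyclobutan-1-one | O=C1CC[C@]1(C)[C@H](O)C=C | intermediate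
9 | (2R)-2-{(1R)-1-[(tert-butyldimethylsilyl)oxy]prop-2-en-1-yl}-2-methylcyclobutan-1-one | O=C1CC[C@]1(C)[C@H](O[Si](C)(C)C(C)(C)C)C=C | intermediate
10 | (1R,2R)-1-(dibromomethyl)-2-methyl-2-{(1R)-1-[(tert-butyldimethylsilyl)oxy]prop-2-en-1-yl}cyclobutan-1-ol | BrC(Br)[C@@]1(O)CC[C@]1(C)[C@H](O[Si](C)(C)C(C)(C)C)C=C | intermediate
11 | 3-methylbut-3-en-1-ol | C=C(C)CCO | starting material
12 | 3-methylbut-3-enal | C=C(C)CC=O | intermediate
13 | lithium β-oxido carbenoid from 10 | [Li]C(Br)[C@@]1(O[Li])CC[C@]1(C)[C@H](O[Si](C)(C)C(C)(C)C)C=C | intermediate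
14 | lithium enolate of the ring-enlarged cyclopentanone (C4(OLi)=C5H) | C=C[C@@H](O[Si](C)(C)C(C)(C)C)[C@@]1(C)CCC(O[Li])=C1 | intermediate
15 | chlorozinc enolate of the ring-enlarged cyclopentanone | C=C[C@@H](O[Si](C)(C)C(C)(C)C)[C@@]1(C)CCC(O[Zn]Cl)=C1 | intermediate
16 | (2S,3S)-2-[(1S)-1-hydroxy-3-methylbut-3-en-1-yl]-3-methyl-3-{(1R)-1-[(tert-butyldimethylsilyl)oxy]prop-2-en-1-yl}cyclopentan-1-one | C=C[C@@H](O[Si](C)(C)C(C)(C)C)[C@@]1(C)CCC(=O)[C@@H]1[C@@H](O)CC(C)=C | intermediate
17 | (1S,5S,6S,10R)-10-[(tert-butyldimethylsilyl)oxy]-6-hydroxy-1,8-dimethylbicyclo[5.3.0]dec-8-en-4-one (daucane numbering, trans-fused) | CC(C)(C)[Si](C)(C)O[C@@H]1C=C(C)C[C@H](O)[C@@H]2[C@]1(C)CCC2=O | intermediate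
18 | (1S,4R,5S,6S,10R)-10-[(tert-butyldimethylsilyl)oxy]dauc-8-ene-4,6-diol | CC(C)(C)[Si](C)(C)O[C@@H]1C=C(C)C[C@H](O)[C@@H]2[C@]1(C)CC[C@@]2(O)C(C)C | intermediate
19 | 4-acetoxybenzoyl chloride | CC(=O)Oc1ccc(cc1)C(Cl)=O | starting material
20 | 6-O-(4-acetoxybenzoyl) derivative of 18 | CC(C)(C)[Si](C)(C)O[C@@H]1C=C(C)C[C@H](OC(=O)c2ccc(OC(C)=O)cc2)[C@@H]2[C@]1(C)CC[C@@]2(O)C(C)C | intermediate
21 | (1S,4R,5S,6S,10R)-6-(4-acetoxybenzoyloxy)dauc-8-ene-4,10-diol | O[C@@H]1C=C(C)C[C@H](OC(=O)c2ccc(OC(C)=O)cc2)[C@@H]2[C@]1(C)CC[C@@]2(O)C(C)C | intermediate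
22 | angelic acid | C/C=C(/C)C(=O)O | starting material
23 | angelic 2,4,6-trichlorobenzoic anhydride | C/C=C(/C)C(=O)OC(=O)c1c(Cl)cc(Cl)cc1Cl | intermediate
24 | 10-O-angeloyl derivative of 21 | C/C=C(/C)C(=O)O[C@@H]1C=C(C)C[C@H](OC(=O)c2ccc(OC(C)=O)cc2)[C@@H]2[C@]1(C)CC[C@@]2(O)C(C)C | intermediate
25 | (1S,4R,5S,6S,10R)-10-angeloyloxy-6-(4-hydroxybenzoyloxy)dauc-8-en-4-ol | C/C=C(/C)C(=O)O[C@@H]1C=C(C)C[C@H](OC(=O)c2ccc(O)cc2)[C@@H]2[C@]1(C)CC[C@@]2(O)C(C)C | target

Total step count: 14. Longest linear sequence: 13 steps (steps 1 to 6 and 8 to 14).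

Steps most likely to fail

Step 8. The C3 methylene may migrate in place of C1. The acidic α-position of 12 may transfer a proton to the enolate. The anti selectivity at C6 may erode. The fallback uses known chemistry, sets out from 9 (with 12) and comes back at 16.
- Aldehyde 12 would be converted by Takai olefination (CHI3, CrCl2, THF) into (1E)-1-iodo-4-methylpenta-1,4-diene F1.
- Iodine–lithium exchange (t-BuLi, Et2O, −78 °C) and addition to 9 would give the (E)-alkenylcyclobutanol F2.
- A hydroxyl-directed catalytic asymmetric epoxidation of this tertiary allylic alcohol would follow (Hf(OtBu)4, chiral bishydroxamic acid ligand chosen for the required face, cumene hydroperoxide, toluene). It is chemoselective for the allylic C5=C6 bond and would give the trans-(5R,6S)-epoxy alcohol F3.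
- BF3·OEt2 (CH2Cl2, −78 °C) would then trigger the semipinacol ring enlargement of the α-hydroxy epoxide. The quaternary C1 migrates to C5 with inversion there, and O6 keeps its configuration.

Step 10. Enolisation, β-hydride reduction by the branched Grignard reagent or retro-aldol opening of the C6 alkoxide may outrun addition. The fallback sets out from 17 and comes back at 18. 2-Propenylmagnesium bromide with CeCl3 (THF, −78 °C) is an sp2 nucleophile without β-hydrogens and would give the isopropenyl carbinol F4. Hydrogenation with RhCl(PPh3)3 and H2 (benzene, rt) should then saturate only the 1,1-disubstituted alkene and leave the trisubstituted ring alkene.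

Step 3. The carbometalation may be sluggish, may deliver methyl to C10 or across the enyne terminus, or may open the cyclopropanolate. The fallback sets out from 1 (through hemiacetal 2) and comes back at 6. Pent-1-en-3-yne would be hydrozirconated with Cp2ZrHCl (zirconium next to the methyl group, syn addition) and iodinated with I2 to give (3E)-4-iodopenta-1,3-diene F5. Iodine–lithium exchange (t-BuLi, Et2O, −78 °C) and addition to the bromomagnesium salt of 2 (from 2 and MeMgBr) would give 6 with the alkene geometry already fixed.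

Further compounds
F1 | step 8 | (1E)-1-iodo-4-methylpenta-1,4-diene | C=C(C)C/C=C/I
F2 | step 8 | 1-[(1E)-4-methylpenta-1,4-dien-1-yl]cyclobutanol from 9 (alkenyl group cis to the C1 methyl) | C=C(C)C/C=C/[C@@]1(O)CC[C@]1(C)[C@H](O[Si](C)(C)C(C)(C)C)C=C
F3 | step 8 | trans-(5R,6S)-epoxide of F2 | C=C(C)C[C@@H]1O[C@H]1[C@@]2(O)CC[C@]2(C)[C@H](O[Si](C)(C)C(C)(C)C)C=C
F4 | step 10 | C4 isopropenyl carbinol (4β-OH) from 17 | CC(C)(C)[Si](C)(C)O[C@@H]1C=C(C)C[C@H](O)[C@@H]2[C@]1(C)CC[C@@]2(O)C(C)=C
F5 | step 3 | (3E)-4-iodopenta-1,3-diene | C=C/C=C(\C)I
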